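The dihydrofuran ring shares C3a and C7a with ring C. Stripping ring C away leaves O1–C7a–C3a–C3–C2 as a cis-β,γ-disubstituted γ-butyrolactone that already carries both ring stereocentres. Ring C is therefore built last onto this lactone: its cyclic silyl ketene acetal (C7a=C3a) adds in an inverse-demand [4+2] sense to methyl 3-bromocoumalate, and loss of CO2 and silanol gives the cis-2-aryl-2,3-dihydrobenzofuran in one operation, with bromine at C7 (future methoxy) and an ester at C5 (future hydroxypropyl chain). The lactone comes from an auxiliary-controlled anti-aldol reaction. The erythro arylglycerol arm follows by a second auxiliary aldol and inversion at C7′.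

Key step: step 10

Assumption: the SMILES is read as a cis-(2R,3R)-dihydrobenzofuran with an erythro-(7′R,8′S) arylglycerol arm (C7′ benzylic carbinol, C8′ aryloxy carbon, C9′ CH2OH); the ring B oxygen is carried as a benzyl ether, because acid needed to unmask an acetal would strip the primary silyl ether and endanger the acid-labile cis C2–O1 bond. TBS = tert-butyldimethylsilyl.

Step 1
Reactants: 1 syringaldehyde
Product: 2 4-(benzyloxy)-3,5-dimethoxybenzaldehyde
Conditions: BnBr, K2CO3, DMF, 60 °C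
Reagents that add atoms: benzyl bromide, BrCc1ccccc1
Why: Williamson etherification of the phenoxide; benzyl is chosen because neutral hydrogenolysis later removes it in the same operation that saturates the side chain.

Step 2
Reactants: 3 (R)-4-benzyloxazolidin-2-one; 4 pent-4-enoyl chloride
Product: 5 (R)-4-benzyl-3-(pent-4-enoyl)oxazolidin-2-one
Conditions: n-BuLi, THF, −78 °C; then 4, −78 → 0 °C
Reagents that add atoms: none
Why: N-acylation of the lithiated oxazolidinone by the acid chloride (standard auxiliary loading).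

Step 3
Reactants: 5 (R)-4-benzyl-3-(pent-4-enoyl)oxazolidin-2-one; 2 4-(benzyloxy)-3,5-dimethoxybenzaldehyde
Product: 7 (R)-4-benzyl-3-[(2S)-2-[(R)-[4-(benzyloxy)-3,5-dimethoxyphenyl](hydroxy)methyl]pent-4-enoyl]oxazolidin-2-one, via trimethylsilyl ether 6 (not isolated)
Conditions: MgCl2 (0.2 equiv), Et3N (2 equiv), Me3SiCl (1.5 equiv), EtOAc, 23 °C; then CF3CO2H (cat.), MeOH
Reagents that add atoms: none
Why: Evans magnesium-halide-catalysed direct anti-aldol reaction: the chelated Z-enolate should add to the non-enolisable aldehyde on the face away from the auxiliary benzyl group through a boat-like transition state, with silyl trapping driving the equilibrium, so the auxiliary sets both new centres (future C3 and C2) as the (2S,3R) anti pair.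

Step 4
Reactants: 7 anti-aldol imide
Product: 8 (1R,2R)-2-allyl-1-[4-(benzyloxy)-3,5-dimethoxyphenyl]propane-1,3-diol
Conditions: LiBH4 (2 equiv), H2O (1 equiv), Et2O, 0 °C
Reagents that add atoms: none
Why: Hydride reduction of the activated exocyclic imide carbonyl releases the auxiliary and gives the 1,3-diol without touching the alkene, the ethers or either stereocentre.

Step 5
Reactants: 8 (1R,2R)-2-allyl-1-[4-(benzyloxy)-3,5-dimethoxyphenyl]propane-1,3-diol
Product: 9 (1R,2R)-1-[4-(benzyloxy)-3,5-dimethoxyphenyl]-2-[(tert-butyldimethylsilyloxy)methyl]pent-4-en-1-ol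
Conditions: tBuMe2SiCl (1.05 equiv), imidazole, CH2Cl2, 0 °C
Reagents that add atoms: tert-butyl(chloro)dimethylsilane, CC(C)(C)[Si](C)(C)Cl
Why: Chemoselective silylation of the primary alcohol over the hindered secondary benzylic alcohol.

Step 6
Reactants: 9 (1R,2R)-1-[4-(benzyloxy)-3,5-dimethoxyphenyl]-2-[(tert-butyldimethylsilyloxy)methyl]pent-4-en-1-ol
Product: 12 (4R,5R)-5-[4-(benzyloxy)-3,5-dimethoxyphenyl]-4-[(tert-butyldimethylsilyloxy)methyl]tetrahydrofuran-2-ol (anomer mixture), via triol 10 (not isolated), via hydroxy aldehyde 11 (not isolated)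
Conditions: OsO4 (2 mol%), NaIO4 (4 equiv), 2,6-lutidine (2 equiv), 1,4-dioxane/H2O 3:1, rt
Reagents that add atoms: osmium tetroxide, O=[Os](=O)(=O)=O (catalytic oxygen carrier); sodium periodate, [Na+].[O-]I(=O)(=O)=O (terminal oxygen source)
Why: Lemieux–Johnson oxidation: catalytic dihydroxylation of the terminal alkene and periodate cleavage give the aldehyde, which closes onto the benzylic hydroxyl as the five-membered lactol under buffered conditions that the electron-rich arene tolerates.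

Step 7
Reactants: 12 lactol
Product: 13 (4R,5R)-5-[4-(benzyloxy)-3,5-dimethoxyphenyl]-4-[(tert-butyldimethylsilyloxy)methyl]dihydrofuran-2(3H)-one (cis lactone)
Conditions: TEMPO (0.1 equiv), PhI(OAc)2 (1.5 equiv), CH2Cl2, rt
Reagents that add atoms: none
Why: Oxoammonium (TEMPO) oxidation of the lactol to the γ-lactone; no stereocentre is α to the new carbonyl, so the cis relationship that follows from the anti-aldol geometry is kept.

Step 8
Reactants: 13 cis lactone
Product: 14 tert-butyl{[(2R,3R)-2-[4-(benzyloxy)-3,5-dimethoxyphenyl]-3-[(tert-butyldimethylsilyloxy)methyl]-2,3-dihydrofuran-5-yl]oxy}dimethylsilane (cyclic silyl ketene acetal of 13)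
Conditions: LiN(iPr)2 (1.1 equiv), THF, −78 °C; tBuMe2SiCl (1.2 equiv), DMPU, −78 °C → rt; pentane filtration, used crude
Reagents that add atoms: tert-butyl(chloro)dimethylsilane, CC(C)(C)[Si](C)(C)Cl
Why: Kinetic α-deprotonation of the lactone and O-silylation (silyl chloride in a dipolar cosolvent favours O over C) give the cyclic silyl ketene acetal; C4 carries no leaving group, so no β-elimination competes.

Step 9
Reactants: 15 methyl coumalate
Product: 16 methyl 3-bromocoumalate (methyl 3-bromo-2-oxo-2H-pyran-5-carboxylate)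
Conditions: Br2 (1.1 equiv), CH2Cl2, 0 °C → rt; then Et3N (1.2 equiv), 0 °C
Reagents that add atoms: bromine, BrBr
Why: Electrophilic bromination of the 2-pyrone at C3, the only free nucleophilic position of the dienyl ester (C5 is blocked by the ester), with amine taking up HBr.

Step 10
Reactants: 14 cyclic silyl ketene acetal; 16 methyl 3-bromocoumalate
Product: 19 methyl (2R,3R)-2-[4-(benzyloxy)-3,5-dimethoxyphenyl]-7-bromo-3-[(tert-butyldimethylsilyloxy)methyl]-2,3-dihydrobenzofuran-5-carboxylate (cis), via bridged lactone adduct 17 (not isolated), via cyclohexadiene 18 (not isolated)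
Conditions: 16 (1 equiv), 14 (1.5 equiv), toluene, 60 → 100 °C, sealed tube; then DBU (1.5 equiv), rt
Reagents that add atoms: none
Why: Proposed new method: the electron-rich ketene acetal should add to the electron-poor diene of 16 in an inverse-electron-demand [4+2] cycloaddition (concerted but asynchronous, or stepwise through a zwitterion), its nucleophilic β-carbon (future C3a) bonding to pyrone C6 and the acetal carbon (future C7a) to C3 to give bridged lactone 17; cycloreversion then expels CO2 to leave cyclohexadiene 18, and base-assisted loss of tert-butyldimethylsilanol across C7a–C3a aromatises ring C. The closest known reaction is the cycloaddition/decarboxylation/alcohol-elimination benzannulation of 2-pyrone-5-carboxylates with acyclic ketene acetals, which gives para-alkoxybenzoates; a lactone-derived silyl ketene acetal has not been used in it. Ring C is closed by intermolecular [4+2] cycloaddition forming C3a–C4 and C7a–C7, while the oxygen ring is carried over intact from the lactone. No lasting stereocentre is made (C3a and C7a end as sp2 carbons) and C2 and C3 take no part, so the cis relationship from steps 3–7 persists. The step needs regiocontrol, secured by polarity matching (acetal β-carbon to the ester-activated C6, which places O1 para to the ester and bromine at C7), and chemoselective aromatisation, secured because silanolate is the better leaving group and the cyclic oxocarbenium or E1cB pathway keeps the O1–C7a bond.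

Step 11
Reactants: 19 cis 7-bromo-dihydrobenzofuran ester
Product: 20 methyl (2R,3R)-2-[4-(benzyloxy)-3,5-dimethoxyphenyl]-3-[(tert-butyldimethylsilyloxy)methyl]-7-methoxy-2,3-dihydrobenzofuran-5-carboxylate
Conditions: CuI (0.2 equiv), NaOMe (25% in MeOH, 6 equiv), DMF, 100 °C
Reagents that add atoms: sodium methoxide, [Na+].[O-]C
Why: Ullmann-type copper-catalysed C–O coupling of the aryl bromide with methoxide; the methyl ester is degenerate toward methoxide and neither stereocentre bears an acidic hydrogen.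

Step 12
Reactants: 20 7-methoxy ester
Product: 21 [(2R,3R)-2-[4-(benzyloxy)-3,5-dimethoxyphenyl]-3-[(tert-butyldimethylsilyloxy)methyl]-7-methoxy-2,3-dihydrobenzofuran-5-yl]methanol
Conditions: iBu2AlH (2.5 equiv), CH2Cl2, −78 → 0 °C; Rochelle salt work-up
Reagents that add atoms: none
Why: Aluminium hydride reduction of the aryl ester to the benzylic alcohol; silyl and benzyl ethers are inert.

Step 13
Reactants: 21 benzylic alcohol; 22 ethyl (triphenylphosphoranylidene)acetate
Product: 24 ethyl (E)-3-[(2R,3R)-2-[4-(benzyloxy)-3,5-dimethoxyphenyl]-3-[(tert-butyldimethylsilyloxy)methyl]-7-methoxy-2,3-dihydrobenzofuran-5-yl]acrylate, via aldehyde 23 (not isolated)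
Conditions: MnO2 (10 equiv), 22 (1.5 equiv), toluene, 80 °C
Reagents that add atoms: none
Why: Tandem oxidation–Wittig olefination: MnO2 oxidises only the benzylic alcohol and the stabilised ylide traps the aldehyde in situ as the E-cinnamate.

Step 14
Reactants: 24 cinnamate
Product: 25 ethyl 3-[(2R,3R)-3-[(tert-butyldimethylsilyloxy)methyl]-2-(4-hydroxy-3,5-dimethoxyphenyl)-7-methoxy-2,3-dihydrobenzofuran-5-yl]propanoate
Conditions: H2 (1 atm), 10% Pd/C, EtOAc, rt
Reagents that add atoms: none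
Why: Catalytic hydrogenation saturates the cinnamate and hydrogenolyses the benzyl ether in one neutral operation, unmasking the ring B phenol without acid or base that could open the cis C2–O1 bond.

Step 15
Reactants: 3 (R)-4-benzyloxazolidin-2-one; 26 bromoacetyl bromide
Product: 27 (R)-4-benzyl-3-(2-bromoacetyl)oxazolidin-2-one
Conditions: n-BuLi (1.0 equiv), THF, −78 °C; then 26 (1.1 equiv), −78 °C
Reagents that add atoms: none
Why: N-acylation of the lithiated oxazolidinone at low temperature, where acyl substitution outruns displacement of the α-bromide.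

Step 16
Reactants: 25 ring B phenol; 27 (R)-4-benzyl-3-(2-bromoacetyl)oxazolidin-2-one
Product: 28 (R)-4-benzyl-3-{2-[4-[(2R,3R)-3-[(tert-butyldimethylsilyloxy)methyl]-5-(3-ethoxy-3-oxopropyl)-7-methoxy-2,3-dihydrobenzofuran-2-yl]-2,6-dimethoxyphenoxy]acetyl}oxazolidin-2-one
Conditions: K2CO3 (1.5 equiv), acetone, 0 °C → rt
Reagents that add atoms: none
Why: Williamson alkylation: the α-bromo imide is highly SN2-active, so the hindered 2,6-dimethoxyphenoxide should be alkylated under weak base at low temperature before imide cleavage or quinone-methide opening of the phenolic dihydrobenzofuran can intervene.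

Step 17
Reactants: 29 vanillin
Product: 30 4-(tert-butyldimethylsilyloxy)-3-methoxybenzaldehyde
Conditions: tBuMe2SiCl, imidazole, CH2Cl2, rt
Reagents that add atoms: tert-butyl(chloro)dimethylsilane, CC(C)(C)[Si](C)(C)Cl
Why: Standard silylation of the phenol, giving an aldehyde whose protecting group falls in the final fluoride step.

Step 18
Reactants: 28 aryloxyacetyl imide; 30 4-(tert-butyldimethylsilyloxy)-3-methoxybenzaldehyde
Product: 31 (R)-4-benzyl-3-[(2R,3S)-2-{4-[(2R,3R)-3-[(tert-butyldimethylsilyloxy)methyl]-5-(3-ethoxy-3-oxopropyl)-7-methoxy-2,3-dihydrobenzofuran-2-yl]-2,6-dimethoxyphenoxy}-3-[4-(tert-butyldimethylsilyloxy)-3-methoxyphenyl]-3-hydroxypropanoyl]oxazolidin-2-one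
Conditions: Bu2BOTf (1.3 equiv), iPr2NEt (1.5 equiv), CH2Cl2, −78 → 0 °C; 30 (1.3 equiv), −78 → 0 °C; pH 7 buffer, MeOH, 30% H2O2, 0 °C
Reagents that add atoms: none
Why: Evans boron-mediated syn-aldol reaction: the Z-boron enolate of the (R)-imide should react through a chair Zimmerman–Traxler transition state, the auxiliary fixing C8′ and C7′ as the syn (threo) pair, (2R,3S) in the imide; the ethyl ester is not enolised under these conditions.

Step 19
Reactants: 31 syn-aldol imide
Product: 32 (1S,2S)-1-[4-(tert-butyldimethylsilyloxy)-3-methoxyphenyl]-2-{4-[(2R,3R)-3-[(tert-butyldimethylsilyloxy)methyl]-5-(3-hydroxypropyl)-7-methoxy-2,3-dihydrobenzofuran-2-yl]-2,6-dimethoxyphenoxy}propane-1,3-diol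
Conditions: LiBH4 (6 equiv), THF, 0 °C → rt
Reagents that add atoms: none
Why: One hydride reduction takes the imide (auxiliary released) and the ethyl ester to primary alcohols, revealing C9′–OH and completing the 3-hydroxypropyl chain.

Step 20
Reactants: 32 threo triol
Product: 33 (1S,2S)-3-(tert-butyldimethylsilyloxy)-1-[4-(tert-butyldimethylsilyloxy)-3-methoxyphenyl]-2-{4-[(2R,3R)-3-[(tert-butyldimethylsilyloxy)methyl]-5-[3-(tert-butyldimethylsilyloxy)propyl]-7-methoxy-2,3-dihydrobenzofuran-2-yl]-2,6-dimethoxyphenoxy}propan-1-ol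
Conditions: tBuMe2SiCl (2.3 equiv), imidazole (5 equiv), CH2Cl2, 0 °C
Reagents that add atoms: tert-butyl(chloro)dimethylsilane, CC(C)(C)[Si](C)(C)Cl
Why: Selective silylation of the two primary alcohols; the secondary benzylic C7′–OH, flanked by the bulky aryloxy-bearing carbon, should stay free.

Step 21
Reactants: 33 threo benzylic alcohol
Product: 34 (1R,2S)-chloroacetate of the C7′-inverted alcohol [(1R,2S)-3-(tert-butyldimethylsilyloxy)-1-[4-(tert-butyldimethylsilyloxy)-3-methoxyphenyl]-2-(aryloxy)propyl 2-chloroacetate, aryloxy as in 33]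
Conditions: ClCH2CO2H (4 equiv), PPh3 (4 equiv), DIAD (4 equiv), toluene, 0 °C → rt
Reagents that add atoms: chloroacetic acid, OC(=O)CCl
Why: Mitsunobu esterification with the acidic pronucleophile chloroacetic acid should displace the oxyphosphonium by SN2 with inversion at C7′, turning the threo (7′S,8′S) into the erythro (7′R,8′S) series; the non-polar solvent disfavours ionisation.

Step 22
Reactants: 34 erythro chloroacetate
Product: 35 (1R,2S)-3-(tert-butyldimethylsilyloxy)-1-[4-(tert-butyldimethylsilyloxy)-3-methoxyphenyl]-2-{4-[(2R,3R)-3-[(tert-butyldimethylsilyloxy)methyl]-5-[3-(tert-butyldimethylsilyloxy)propyl]-7-methoxy-2,3-dihydrobenzofuran-2-yl]-2,6-dimethoxyphenoxy}propan-1-ol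
Conditions: iBu2AlH (3 equiv), CH2Cl2, −78 °C
Reagents that add atoms: none
Why: Reductive ester cleavage at low temperature frees the C7′ alcohol with retention while the phenol stays silylated, so no base-induced quinone-methide loss of the benzylic ester can occur.

Step 23
Reactants: 35 erythro tetrasilyl ether
Product: 36 (1R,2S)-1-(4-hydroxy-3-methoxyphenyl)-2-{4-[(2R,3R)-3-(hydroxymethyl)-5-(3-hydroxypropyl)-7-methoxy-2,3-dihydrobenzofuran-2-yl]-2,6-dimethoxyphenoxy}propane-1,3-diol (CNP0301567.1)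
Conditions: Bu4NF (8 equiv), AcOH (8 equiv), THF, 0 °C → rt
Reagents that add atoms: none
Why: Fluoride-mediated desilylation removes the aryl and the three alkyl silyl ethers; acetic acid buffering keeps the medium near neutral so that neither the benzylic alcohol nor the cis ring fusion should epimerise.

Compound list
1 | syringaldehyde | COc1cc(C=O)cc(OC)c1O | starting material
2 | 4-(benzyloxy)-3,5-dimethoxybenzaldehyde | COc1cc(C=O)cc(OC)c1OCc1ccccc1 | intermediate
3 | (R)-4-benzyloxazolidin-2-one | O=C1N[C@H](Cc2ccccc2)CO1 | starting material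
4 | pent-4-enoyl chloride | C=CCCC(=O)Cl | starting material
5 | (R)-4-benzyl-3-(pent-4-enoyl)oxazolidin-2-one | C=CCCC(=O)N1[C@H](Cc2ccccc2)COC1=O | intermediate
6 | trimethylsilyl ether of anti-aldol imide 7 (not isolated) | COc1cc([C@H](O[Si](C)(C)C)[C@H](CC=C)C(=O)N2[C@H](Cc3ccccc3)COC2=O)cc(OC)c1OCc1ccccc1 | intermediate
7 | (R)-4-benzyl-3-[(2S)-2-[(R)-[4-(benzyloxy)-3,5-dimethoxyphenyl](hydroxy)methyl]pent-4-enoyl]oxazolidin-2-one | COc1cc([C@H](O)[C@H](CC=C)C(=O)N2[C@H](Cc3ccccc3)COC2=O)cc(OC)c1OCc1ccccc1 | intermediate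
8 | (1R,2R)-2-allyl-1-[4-(benzyloxy)-3,5-dimethoxyphenyl]propane-1,3-diol | COc1cc([C@H](O)[C@H](CC=C)CO)cc(OC)c1OCc1ccccc1 | intermediate
9 | (1R,2R)-1-[4-(benzyloxy)-3,5-dimethoxyphenyl]-2-[(tert-butyldimethylsilyloxy)methyl]pent-4-en-1-ol | COc1cc([C@H](O)[C@H](CC=C)CO[Si](C)(C)C(C)(C)C)cc(OC)c1OCc1ccccc1 | intermediate
10 | (1R,2R)-1-[4-(benzyloxy)-3,5-dimethoxyphenyl]-2-[(tert-butyldimethylsilyloxy)methyl]pentane-1,4,5-triol, C4 epimers (not isolated) | COc1cc([C@H](O)[C@H](CC(O)CO)CO[Si](C)(C)C(C)(C)C)cc(OC)c1OCc1ccccc1 | intermediate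
11 | (3R,4R)-4-[4-(benzyloxy)-3,5-dimethoxyphenyl]-3-[(tert-butyldimethylsilyloxy)methyl]-4-hydroxybutanal (not isolated) | COc1cc([C@H](O)[C@H](CC=O)CO[Si](C)(C)C(C)(C)C)cc(OC)c1OCc1ccccc1 | intermediate
12 | (4R,5R)-5-[4-(benzyloxy)-3,5-dimethoxyphenyl]-4-[(tert-butyldimethylsilyloxy)methyl]tetrahydrofuran-2-ol, anomer mixture | COc1cc([C@@H]2OC(O)C[C@@H]2CO[Si](C)(C)C(C)(C)C)cc(OC)c1OCc1ccccc1 | intermediate
13 | (4R,5R)-5-[4-(benzyloxy)-3,5-dimethoxyphenyl]-4-[(tert-butyldimethylsilyloxy)methyl]dihydrofuran-2(3H)-one, cis | COc1cc([C@@H]2OC(=O)C[C@@H]2CO[Si](C)(C)C(C)(C)C)cc(OC)c1OCc1ccccc1 | intermediate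
14 | tert-butyl{[(2R,3R)-2-[4-(benzyloxy)-3,5-dimethoxyphenyl]-3-[(tert-butyldimethylsilyloxy)methyl]-2,3-dihydrofuran-5-yl]oxy}dimethylsilane | COc1cc([C@@H]2OC(O[Si](C)(C)C(C)(C)C)=C[C@@H]2CO[Si](C)(C)C(C)(C)C)cc(OC)c1OCc1ccccc1 | intermediate
15 | methyl coumalate (methyl 2-oxo-2H-pyran-5-carboxylate) | COC(=O)C1=COC(=O)C=C1 | starting material
16 | methyl 3-bromocoumalate | COC(=O)C1=COC(=O)C(Br)=C1 | intermediate
17 | bridged cycloadduct: methyl 4-bromo-3-oxo-2-oxabicyclo[2.2.2]oct-5-ene-6-carboxylate fused at C7/C8 to the 2-aryl-3-(silyloxymethyl)tetrahydrofuran, silyloxy at C8, isomer mixture at the new centres (not isolated) | COC(=O)C1=CC2(Br)C(=O)OC1C1[C@H](CO[Si](C)(C)C(C)(C)C)[C@H](c3cc(OC)c(OCc4ccccc4)c(OC)c3)OC12O[Si](C)(C)C(C)(C)C | intermediate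
18 | methyl (2R,3R)-2-[4-(benzyloxy)-3,5-dimethoxyphenyl]-7-bromo-7a-(tert-butyldimethylsilyloxy)-3-[(tert-butyldimethylsilyloxy)methyl]-2,3,3a,7a-tetrahydrobenzofuran-5-carboxylate (not isolated) | COC(=O)C1=CC2[C@H](CO[Si](C)(C)C(C)(C)C)[C@H](c3cc(OC)c(OCc4ccccc4)c(OC)c3)OC2(O[Si](C)(C)C(C)(C)C)C(Br)=C1 | intermediate
19 | methyl (2R,3R)-2-[4-(benzyloxy)-3,5-dimethoxyphenyl]-7-bromo-3-[(tert-butyldimethylsilyloxy)methyl]-2,3-dihydrobenzofuran-5-carboxylate, cis | COc1cc([C@@H]2Oc3c(Br)cc(C(=O)OC)cc3[C@@H]2CO[Si](C)(C)C(C)(C)C)cc(OC)c1OCc1ccccc1 | intermediate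
20 | methyl (2R,3R)-2-[4-(benzyloxy)-3,5-dimethoxyphenyl]-3-[(tert-butyldimethylsilyloxy)methyl]-7-methoxy-2,3-dihydrobenzofuran-5-carboxylate | COc1cc([C@@H]2Oc3c(OC)cc(C(=O)OC)cc3[C@@H]2CO[Si](C)(C)C(C)(C)C)cc(OC)c1OCc1ccccc1 | intermediate
21 | [(2R,3R)-2-[4-(benzyloxy)-3,5-dimethoxyphenyl]-3-[(tert-butyldimethylsilyloxy)methyl]-7-methoxy-2,3-dihydrobenzofuran-5-yl]methanol | COc1cc([C@@H]2Oc3c(OC)cc(CO)cc3[C@@H]2CO[Si](C)(C)C(C)(C)C)cc(OC)c1OCc1ccccc1 | intermediate
22 | ethyl (triphenylphosphoranylidene)acetate | CCOC(=O)C=P(c1ccccc1)(c1ccccc1)c1ccccc1 | starting material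
23 | (2R,3R)-2-[4-(benzyloxy)-3,5-dimethoxyphenyl]-3-[(tert-butyldimethylsilyloxy)methyl]-7-methoxy-2,3-dihydrobenzofuran-5-carbaldehyde (not isolated) | COc1cc([C@@H]2Oc3c(OC)cc(C=O)cc3[C@@H]2CO[Si](C)(C)C(C)(C)C)cc(OC)c1OCc1ccccc1 | intermediate
24 | ethyl (E)-3-[(2R,3R)-2-[4-(benzyloxy)-3,5-dimethoxyphenyl]-3-[(tert-butyldimethylsilyloxy)methyl]-7-methoxy-2,3-dihydrobenzofuran-5-yl]acrylate | COc1cc([C@@H]2Oc3c(OC)cc(/C=C/C(=O)OCC)cc3[C@@H]2CO[Si](C)(C)C(C)(C)C)cc(OC)c1OCc1ccccc1 | intermediate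
25 | ethyl 3-[(2R,3R)-3-[(tert-butyldimethylsilyloxy)methyl]-2-(4-hydroxy-3,5-dimethoxyphenyl)-7-methoxy-2,3-dihydrobenzofuran-5-yl]propanoate | COc1cc([C@@H]2Oc3c(OC)cc(CCC(=O)OCC)cc3[C@@H]2CO[Si](C)(C)C(C)(C)C)cc(OC)c1O | intermediate
26 | bromoacetyl bromide | BrCC(Br)=O | starting material
27 | (R)-4-benzyl-3-(2-bromoacetyl)oxazolidin-2-one | O=C(CBr)N1[C@H](Cc2ccccc2)COC1=O | intermediate
28 | (R)-4-benzyl-3-{2-[4-[(2R,3R)-3-[(tert-butyldimethylsilyloxy)methyl]-5-(3-ethoxy-3-oxopropyl)-7-methoxy-2,3-dihydrobenzofuran-2-yl]-2,6-dimethoxyphenoxy]acetyl}oxazolidin-2-one | COc1cc([C@@H]2Oc3c(OC)cc(CCC(=O)OCC)cc3[C@@H]2CO[Si](C)(C)C(C)(C)C)cc(OC)c1OCC(=O)N1[C@H](Cc2ccccc2)COC1=O | intermediate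
29 | vanillin | COc1cc(C=O)ccc1O | starting material
30 | 4-(tert-butyldimethylsilyloxy)-3-methoxybenzaldehyde | COc1cc(C=O)ccc1O[Si](C)(C)C(C)(C)C | intermediate
31 | syn-aldol imide, (2R,3S) in the acyl chain (threo) | COc1cc([C@H](O)[C@H](C(=O)N2[C@H](Cc3ccccc3)COC2=O)Oc2c(OC)cc([C@@H]3Oc4c(OC)cc(CCC(=O)OCC)cc4[C@@H]3CO[Si](C)(C)C(C)(C)C)cc2OC)ccc1O[Si](C)(C)C(C)(C)C | intermediate
32 | (7′S,8′S)-threo triol with aryl and C3-methylene silyl ethers | COc1cc([C@H](O)[C@H](CO)Oc2c(OC)cc([C@@H]3Oc4c(OC)cc(CCCO)cc4[C@@H]3CO[Si](C)(C)C(C)(C)C)cc2OC)ccc1O[Si](C)(C)C(C)(C)C | intermediate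
33 | (7′S,8′S)-threo tetrasilyl ether with free C7′ hydroxyl | COc1cc([C@H](O)[C@H](CO[Si](C)(C)C(C)(C)C)Oc2c(OC)cc([C@@H]3Oc4c(OC)cc(CCCO[Si](C)(C)C(C)(C)C)cc4[C@@H]3CO[Si](C)(C)C(C)(C)C)cc2OC)ccc1O[Si](C)(C)C(C)(C)C | intermediate
34 | (7′R,8′S)-erythro C7′ chloroacetate of the tetrasilyl ether | COc1cc([C@@H](OC(=O)CCl)[C@H](CO[Si](C)(C)C(C)(C)C)Oc2c(OC)cc([C@@H]3Oc4c(OC)cc(CCCO[Si](C)(C)C(C)(C)C)cc4[C@@H]3CO[Si](C)(C)C(C)(C)C)cc2OC)ccc1O[Si](C)(C)C(C)(C)C | intermediate
35 | (7′R,8′S)-erythro tetrasilyl ether with free C7′ hydroxyl | COc1cc([C@@H](O)[C@H](CO[Si](C)(C)C(C)(C)C)Oc2c(OC)cc([C@@H]3Oc4c(OC)cc(CCCO[Si](C)(C)C(C)(C)C)cc4[C@@H]3CO[Si](C)(C)C(C)(C)C)cc2OC)ccc1O[Si](C)(C)C(C)(C)C | intermediate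
36 | (1R,2S)-1-(4-hydroxy-3-methoxyphenyl)-2-{4-[(2R,3R)-3-(hydroxymethyl)-5-(3-hydroxypropyl)-7-methoxy-2,3-dihydrobenzofuran-2-yl]-2,6-dimethoxyphenoxy}propane-1,3-diol | COc1cc([C@@H](O)[C@H](CO)Oc2c(OC)cc([C@@H]3Oc4c(OC)cc(CCCO)cc4[C@@H]3CO)cc2OC)ccc1O | target

Total step count: 23. Longest linear sequence: 19 steps (1, 3–8, 10–14, 16, 18–23).

Steps most likely to fail

Step 10. The ketene acetal may add only at C6 in a Michael sense without ring closure (followed by opening of the pyrone), bond formation at the brominated C3 may be sterically retarded, or aromatisation may proceed by cleavage of the O1–C7a bond instead of silanol loss. The fallback uses known chemistry, sets out from 2 and returns at 24, and bypasses the pyrone step entirely. NaBH4 in MeOH reduces 2 to [4-(benzyloxy)-3,5-dimethoxyphenyl]methanol F1. Mitsunobu etherification (PPh3, DIAD, THF) of F1 with purchased methyl 4-hydroxy-3-iodo-5-methoxybenzoate gives the aryl benzyl ether F2. Palladium-catalysed coupling of the aryl iodide with ethyl diazoacetate (Pd(PPh3)4, Ag2CO3, Et3N, toluene, rt) gives the aryldiazoacetate F3. Enantioselective intramolecular carbenoid insertion into the benzylic ether C–H bond (Rh2(S-PTTL)4 or its mirror-image complex, whichever gives the 2R series, toluene, −60 °C) closes the oxygen ring with the kinetically preferred cis geometry to give diester F4. LiAlH4 (THF, −20 °C) reduces both esters to diol F5. MnO2 with ylide 22 converts only the benzylic alcohol into the hydroxymethyl cinnamate F6, and silylation (tBuMe2SiCl, imidazole) then gives 24.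

Step 21. Partial ionisation at the electron-rich benzylic centre would erode stereochemical fidelity at C7′, and elimination of the oxyphosphonium to an enol ether may compete. The fallback sets out from 33 and returns at 35. Dess–Martin periodinane (NaHCO3, CH2Cl2) oxidises the benzylic alcohol to the α-aryloxy ketone F7. Chelation-controlled hydride reduction (Zn(BH4)2, Et2O, −30 °C; zinc bridging the carbonyl and aryloxy oxygens, hydride entering past the C8′ hydrogen) should then give the erythro alcohol 35 directly, making 34 and step 22 unnecessary.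

Step 3. Conversion may be low with the electron-rich aldehyde (reversible aldol addition, slow silyl trapping) and anti selectivity may erode. The fallback sets out from 2 and returns at 8. Roskamp homologation of 2 with ethyl diazoacetate (NbCl5 cat., CH2Cl2) gives β-keto ester F8. Asymmetric hydrogenation (RuCl2[(S)-BINAP], H2, EtOH) gives the (R)-β-hydroxy ester F9. Fráter–Seebach alkylation of its dianion (LiN(iPr)2 2.2 equiv, allyl bromide, THF/DMPU, −78 → −20 °C) installs the allyl group anti to the hydroxyl to give F10, and LiAlH4 reduction then gives diol 8.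

Further compounds
F1 | step 10 | [4-(benzyloxy)-3,5-dimethoxyphenyl]methanol | COc1cc(CO)cc(OC)c1OCc1ccccc1
F2 | step 10 | methyl 4-{[4-(benzyloxy)-3,5-dimethoxybenzyl]oxy}-3-iodo-5-methoxybenzoate | COC(=O)c1cc(I)c(OCc2cc(OC)c(OCc3ccccc3)c(OC)c2)c(OC)c1
F3 | step 10 | methyl 4-{[4-(benzyloxy)-3,5-dimethoxybenzyl]oxy}-3-(1-diazo-2-ethoxy-2-oxoethyl)-5-methoxybenzoate | CCOC(=O)C(=[N+]=[N-])c1cc(C(=O)OC)cc(OC)c1OCc1cc(OC)c(OCc2ccccc2)c(OC)c1
F4 | step 10 | 3-ethyl 5-methyl (2R,3S)-2-[4-(benzyloxy)-3,5-dimethoxyphenyl]-7-methoxy-2,3-dihydrobenzofuran-3,5-dicarboxylate, cis | COc1cc([C@@H]2Oc3c(OC)cc(C(=O)OC)cc3[C@@H]2C(=O)OCC)cc(OC)c1OCc1ccccc1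
F5 | step 10 | [(2R,3R)-2-[4-(benzyloxy)-3,5-dimethoxyphenyl]-7-methoxy-2,3-dihydrobenzofuran-3,5-diyl]dimethanol | COc1cc([C@@H]2Oc3c(OC)cc(CO)cc3[C@@H]2CO)cc(OC)c1OCc1ccccc1
F6 | step 10 | ethyl (E)-3-[(2R,3R)-2-[4-(benzyloxy)-3,5-dimethoxyphenyl]-3-(hydroxymethyl)-7-methoxy-2,3-dihydrobenzofuran-5-yl]acrylate | COc1cc([C@@H]2Oc3c(OC)cc(/C=C/C(=O)OCC)cc3[C@@H]2CO)cc(OC)c1OCc1ccccc1
F7 | step 21 | (S)-3-(tert-butyldimethylsilyloxy)-1-[4-(tert-butyldimethylsilyloxy)-3-methoxyphenyl]-2-{4-[(2R,3R)-3-[(tert-butyldimethylsilyloxy)methyl]-5-[3-(tert-butyldimethylsilyloxy)propyl]-7-methoxy-2,3-dihydrobenzofuran-2-yl]-2,6-dimethoxyphenoxy}propan-1-one | COc1cc(C(=O)[C@H](CO[Si](C)(C)C(C)(C)C)Oc2c(OC)cc([C@@H]3Oc4c(OC)cc(CCCO[Si](C)(C)C(C)(C)C)cc4[C@@H]3CO[Si](C)(C)C(C)(C)C)cc2OC)ccc1O[Si](C)(C)C(C)(C)C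
F8 | step 3 | ethyl 3-[4-(benzyloxy)-3,5-dimethoxyphenyl]-3-oxopropanoate | CCOC(=O)CC(=O)c1cc(OC)c(OCc2ccccc2)c(OC)c1
F9 | step 3 | ethyl (R)-3-[4-(benzyloxy)-3,5-dimethoxyphenyl]-3-hydroxypropanoate | COc1cc([C@H](O)CC(=O)OCC)cc(OC)c1OCc1ccccc1
F10 | step 3 | ethyl (2S,3R)-2-allyl-3-[4-(benzyloxy)-3,5-dimethoxyphenyl]-3-hydroxypropanoate | COc1cc([C@H](O)[C@H](CC=C)C(=O)OCC)cc(OC)c1OCc1ccccc1
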